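Ochre got a small charge of second reagent, 1.30 equiv against 2.00 equiv in teal, and I wanted to see what that does to intermediate A late in the run.

all flasks: starting material 0.10 M

|  | coupling partner | second reagent | solid third reagent | remark | time |
|---|---|---|---|---|---|
| alder | 1.8 equiv | 2 equiv | 0.58 equiv | run made earlier |  |
| ash | 1.8 equiv | 2 equiv | 2.7 equiv | run made earlier |  |
| elm | 1.4 equiv | 2 equiv | 1.1 equiv | run made earlier |  |
| teal | 1.80 equiv | 2.00 equiv | 1.10 equiv |  | 15 h |
| blue | 0.450 equiv | 2.00 equiv | 1.10 equiv |  | 15 h |
| violet | 3.60 equiv | 2.00 equiv | 1.10 equiv |  | 15 h |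
| red | 0.450 equiv | 8.00 equiv | 3.30 equiv |  | 15 h |
| ochre | 1.80 equiv | 1.30 equiv | 0.740 equiv |  | 15 h |

| run | time / h | intermediate A / % | product / % | starting material / % |
|---|---|---|---|---|
| alder | 0.417 | 6.6 | 0 | 92.7 |
| alder | 1.00 | 12.2 | 0 | 84.1 |
| alder | 2.00 | 18.3 | 0 | 71.4 |
| alder | 3.00 | 21.2 | 0.1 | 62.0 |
| alder | 5.00 | 19.7 | 1.1 | 47.0 |
| alder | 6.00 | 18.1 | 1.6 | 40.9 |
| alder | 8.00 | 15.4 | 4.7 | 32.5 |
| ash | 1.00 | 13.1 | 0.8 | 84.5 |
| ash | 2.00 | 18.9 | 0 | 70.7 |
| ash | 3.00 | 20.1 | 0.3 | 61.5 |
| ash | 4.00 | 20.7 | 0.6 | 53.6 |
| ash | 5.00 | 19.3 | 0.9 | 47.1 |
| ash | 6.00 | 18.8 | 2.3 | 41.1 |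
| ash | 8.00 | 15.5 | 4.1 | 31.9 |
| elm | 0.667 | 7.2 | 0.1 | 91.1 |
| elm | 2.00 | 15.2 | 0.2 | 77.2 |
| elm | 4.00 | 17.6 | 0.6 | 61.5 |
| elm | 5.00 | 16.4 | 1.5 | 56.0 |
| elm | 8.00 | 13.2 | 3.7 | 42.8 |

(readings scatter by 0.3 percentage points)

- at the start none of the solid third reagent is in solution

1. the flasks by amount of intermediate A, in percent of the starting material charged, highest first, at 15 h (teal / blue / violet / red / ochre)
2. the same order at 1.5 h (teal / blue / violet / red / ochre)
3. the amount of intermediate A, in percent of the starting material charged of the flask you put first, at 15 h
4. the amount of intermediate A, in percent of the starting material charged of the flask you put last, at 15 h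

Alder and ash, with 0.58 equiv and 2.7 equiv of solid third reagent, read 47.0% and 47.1% of starting material at 5.00 h, so I set the solid aside. I took starting material and coupling partner to react one to one. Alder's last reading then gave 0.102 h⁻¹ for each equivalent of partner, which took ochre to 15.6% of its starting material at 15 h.

I also assumed, untested because these runs never varied second reagent, that intermediate A is lost with second reagent one to one. Second reagent left minus intermediate A left then equals second reagent charged less starting material converted, so it falls as conversion rises. In ochre at 15 h that difference is 45.6% of the starting material charged: the spare reagent, second reagent charged less starting material converted.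

At the top of alder's hump, the reading at 3.00 h, making and loss of intermediate A about balance, which read 0.232 h⁻¹ per equivalent of second reagent.

My way was the steady-state approximation: intermediate A equals its making, 0.0152 h⁻¹ in ochre, divided by that constant times second reagent left, which is spare reagent plus intermediate A. With the spare reagent by itself I got 14.4%. Putting that back gave 11.0%, and once more 11.6%. For red I reckoned starting material at 15 h in the same way, 68.2%. With spare reagent 768%, the same reckoning gave 0.518%.

The forecast, the other way, reasoned that “A's loss slows as the run proceeds” and integrated by hand: ochre > teal > violet > blue > red at 15 h, violet > ochre > teal > blue > red at 1.5 h, top 17.5%, low 0.6%.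

On red the two ways nearly meet; on ochre they part, and mine is the one that cheats. In red, intermediate A lives 0.562 h, far shorter than the 12.0 h in which its making falls. In ochre it lives 7.55 h against 8.80 h, so it still carries what was made earlier, and my figure reads low. I trusted the forecast there.

The flasks gave ochre > teal > violet > blue > red at 15 h and violet > ochre > teal > blue > red at 1.5 h, with ochre at 17.4% and red at 0.567%. By the step to intermediate B alone, with the other concentrations as charged, intermediate A in ochre has a half-life of 2.4 h, short against 15 h. Spare reagent plus that 17.4% makes 63.0% of the starting material charged, and the second reagent standing in ochre was 63.0%.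

    solid third reagent ⇌ third reagent, rate k1*(cs1 - [third reagent]) while solid is left; crystals form when [third reagent] > cs1 (solubility = 0.0650 M, k = 8.00 × 10⁻⁴ min⁻¹)
    intermediate B → decomposed reagent (k = 8.10 × 10⁻⁴ min⁻¹)
    third reagent + intermediate B → product (k = 0.0320 M⁻¹ min⁻¹)
    second reagent + intermediate A → intermediate B (k = 0.0370 M⁻¹ min⁻¹)
    starting material + coupling partner → intermediate A (k = 0.0170 M⁻¹ min⁻¹)

In the neighbour of ochre charged with 0.330 equiv of second reagent, the spare reagent is −51.4%, negative, so at least 51.4% must stand as intermediate A at 15 h. That flask held 58.7%, with 22.2% of its own second reagent left.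

(Readings and results were generated by integration with made-up constants, and the scatter is random.)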